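Readings and results were generated by integration with constants of no real substance; noise was put on by code.

D came slowly, and I began from that slowness. The flasks below differ in E, and each is fed E over the same time.

| setting | alder | larch | eta | epsilon | delta | theta |
|---|---|---|---|---|---|---|
| E | 4.7 mM (fed, over 20 h) | 38 mM (fed, over 20 h) | 35 mM (fed, over 20 h) | 50 mM (fed, over 20 h) | 12 mM (fed, over 20 h) | 8.0 mM (fed, over 20 h) |
| J | 45.5 mM | 45.5 mM | 45.5 mM | 45.5 mM | 45.5 mM | 45.5 mM |
| temperature | −10 °C | 5 °C | 5 °C | 5 °C | 5 °C | 5 °C |
| remark | run made earlier; the fed solution adds 0.50 times the starting volume | run made earlier; the fed solution adds 0.50 times the starting volume | the fed solution adds 0.50 times the starting volume | the fed solution adds 0.50 times the starting volume | the fed solution adds 0.50 times the starting volume | the fed solution adds 0.50 times the starting volume |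
| time |  |  | 15 d | 15 d | 15 d | 15 d |

- alder (time / d: D / %): 2.50: 0; 4.00: 0.3; 6.00: 0; 8.00: 0.8; 12.0: 0.9; 20.0: 4.0; 30.0: 5.5
- larch (time / d: D / %): 0.833: 0.6; 2.50: 1.2; 4.00: 2.3; 6.00: 4.4; 10.0: 7.1; 12.0: 8.7; 15.0: 10.5

(readings scatter by 0.5 percentage points)

- the flasks put in order of amount of D, in percent of the E charged, best first, at 15 d (eta / epsilon / delta / theta)
- the amount of D, in percent of the E charged of the flask you put first, at 15 d
- the amount of D, in percent of the E charged of the flask you put last, at 15 d

- every charge counts on the volume at the start, and the solution that is fed holds the whole dose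

In the larch run, D crept from 0.6% at 0.833 d, when the feed ended, to 10.5% at 15.0 d. So my ledger would not close. Of c(E) = 38 mM charged, the D entry held 3.99 mM, and 34.0 mM stood unaccounted for, as E itself or as something unread.

I therefore turned the ledger round and counted J. If each E that reacts takes one J, that debt comes due whether or not D has appeared. In epsilon, c(J) = 45.5 mM met c(E) = 50 mM, a ratio of 0.910. I called this the J cover, the moles of J charged per mole of E charged. It was 1.30 in eta, 3.79 in delta and 5.69 in theta.

J started alike in these flasks, but the comparison drifts: each percent of E taken costs 1.10 percent of the J in epsilon and 0.176 percent in theta. With less J than E, J was the limiting reagent in epsilon, and the last ledger entry there was 9.00% of the E left uncovered. I expected D to follow the cover, with theta first and epsilon last, but the cover gave me no figure for D.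

The forecast gave theta > delta > eta > epsilon, with 10.8% for the first flask and 10.3% for the last. Its ground was “percent yield almost independent of E”.

The flasks gave theta > delta > eta > epsilon, with theta at 39.7% and epsilon at 1.20%.

    E + J → L (k = 1.20 /M/h, Ea = 48.0 kJ/mol)
    L → X (k = 0.00220 /h, Ea = 106 kJ/mol)
    J + X ⇌ D (K = 380 /M, k = 0.860 /M/h, Ea = 63.0 kJ/mol, ΔH = 12.0 kJ/mol)
    E + D → G (k = 2.60 /M/h, Ea = 68.0 kJ/mol)
    E → Z (k = 6.60 × 10⁻⁵ /h, Ea = 106 kJ/mol)
    (constants at 5 °C)

In epsilon, L stood at 26.9% when the feed ended, with J at 69.9% of its charge. By 15.0 d, L had risen to 41.9%, X stood at 33.5%, and J was down to 1.01% of its charge. E stood at 10.6% then, against the 9.00% the cover had left uncovered.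

In a neighbour flask, epsilon with c(E) = 200 mM, the cover is 0.227, which leaves 77.2% of the E uncovered. The computed flask holds E at 75.5% and Z at 1.77%, with J at 0% and D at 0%.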